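The bicyclic core is cut at the C4–C5 bond of ring A. With ring B drawn as a cyclohexadienone, C10 (bearing the C20 methyl, flanked by C5 and C9) is prochiral, and C4, which ends with two identical acetoxymethyl arms, can enter as an aldehyde carbon. A chiral triazolylidene turns that aldehyde into an acyl anion equivalent that adds to C5 of one enantiotopic enone arm. This one operation closes ring A, fixes C10 and leaves a C4 ketone and a C7 enone, from which C17, C9 and the side chain are developed. The precursor is the achiral 4-methyl-4-(4-oxobutyl)cyclohexa-2,5-dienone, made in four steps.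

Key step: step 5

Remarks
- Labdane numbering is used for the bicyclic compounds (ring A: C1–C5 and C10; ring B: C5–C10; C20 is the methyl on C10, C17 the carbon on C8, C11 onwards the chain on C9). "Syn" and "anti" give the face relative to C20.
- Assumption: which antipode of the triazolium salt leads to (4aS,8aR)-12 cannot be predicted for this all-carbon tether, so it is fixed by a pilot run; both antipodes are accessible from the enantiomeric cis-1-aminoindan-2-ols.

Step 1
Reactants: 1 methacrolein (2-methylprop-2-enal); 2 but-3-en-1-ylmagnesium bromide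
Product: 4 2-methylhept-6-enal (racemic), via silyl enol ether 3 (not isolated)
Conditions: CuBr·SMe2 (5 mol%), Me3SiCl, HMPA, THF, −78 °C; then 1 M HCl, 0 °C
Reagents that add atoms: none
Why: Copper-catalysed conjugate addition of the Grignard reagent, in which Me3SiCl traps the enolate as its silyl enol ether and suppresses 1,2-addition, and acidic work-up releases the α-methyl aldehyde; its stereocentre is formed racemic and is of no consequence because that carbon becomes the prochiral quaternary centre.

Step 2
Reactants: 4 2-methylhept-6-enal; 5 but-3-en-2-one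
Product: 8 4-methyl-4-(pent-4-en-1-yl)cyclohex-2-en-1-one (racemic), via enamine 6 (not isolated), via keto aldehyde 7 (not isolated)
Conditions: pyrrolidine (1.2 equiv), toluene, reflux with azeotropic removal of water; then 5, 0 → 23 °C; then AcOH–NaOAc–H2O, 80 °C
Reagents that add atoms: none
Why: Enamine-mediated Robinson annulation, in which the enamine of the α-branched aldehyde adds to the enone in Michael fashion and, after hydrolysis, the methyl ketone closes onto the aldehyde by aldol condensation to give the 4,4-disubstituted cyclohexenone, whose single stereocentre disappears in step 3.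

Step 3
Reactants: 8 4-methyl-4-(pent-4-en-1-yl)cyclohex-2-en-1-one
Product: 9 4-methyl-4-(pent-4-en-1-yl)cyclohexa-2,5-dien-1-one
Conditions: DDQ (2 equiv), 1,4-dioxane, reflux
Reagents that add atoms: none
Why: Quinone dehydrogenation (hydride abstraction from the enol, then proton loss) can only give the cross-conjugated dienone in a 4,4-disubstituted ring, and the isolated terminal alkene has no activated C–H to compete; the product is achiral.

Step 4
Reactants: 9 4-methyl-4-(pent-4-en-1-yl)cyclohexa-2,5-dien-1-one
Product: 11 4-methyl-4-(4-oxobutyl)cyclohexa-2,5-dien-1-one, via ozonide 10 (not isolated)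
Conditions: O3, CH2Cl2, −78 °C (Sudan Red 7B as end-point indicator); then PPh3, −78 → 23 °C
Reagents that add atoms: ozone, [O-][O+]=O
Why: Ozonolysis with reductive work-up, in which the electron-rich terminal alkene cycloadds ozone far faster than the two electron-poor dienone alkenes and the indicator dye marks the end point before these are touched.

Step 5
Reactants: 11 4-methyl-4-(4-oxobutyl)cyclohexa-2,5-dien-1-one
Product: 12 (4aS,8aR)-4a-methyl-4a,5,6,7-tetrahydronaphthalene-2,8(1H,8aH)-dione (cis-fused 10-methyl-octal-8-ene-4,7-dione; H-5 syn to C20)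
Conditions: aminoindanol-derived N-pentafluorophenyl triazolium tetrafluoroborate (20 mol%), KN(SiMe3)2 (20 mol%), toluene, 23 °C
Reagents that add atoms: none
Why: The triazolium salt is deprotonated to the free carbene, which adds to the C4 aldehyde; proton transfer gives the nucleophilic enaminol (acyl anion equivalent), which adds in Michael fashion to C5 of one enone arm, and tautomerisation with expulsion of the carbene leaves the C4 ketone. The closest known reaction type is the enantioselective intramolecular Stetter reaction used to desymmetrise 4,4-disubstituted cyclohexadienones that carry a tethered aldehyde. Ring A closes by 6-exo-trig attack of C4 on C5. C10 is set by the catalyst, whose chiral environment decides which of the two enantiotopic arms (C5=C6 or C9=C8) is attacked, while C5 is set by the substrate, because the three-carbon tether can deliver C4 only to the face of C5 on which C1 stands, so that H-5 ends syn to C20 (cis fusion). The step needs enantiotopic-group selectivity and 1,4- rather than 1,2-reactivity; the substrate secures both because the two arms are identical and equidistant from the aldehyde, the tether reaches only the β-carbons, and the hindered dienone carbonyl is a poor benzoin-type acceptor.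

Step 6
Reactants: 12 cis-fused enedione
Product: 13 (4aS,8aS)-4a-methyl-4a,5,6,7-tetrahydronaphthalene-2,8(1H,8aH)-dione (trans-fused; H-5 anti to C20)
Conditions: DBU (0.2 equiv), toluene, 23 °C; chromatography with resubmission of recovered 12
Reagents that add atoms: none
Why: Base-mediated epimerisation through the C4 enolate (C5 is the only stereocentre α to a carbonyl), in which the trans-fused ketone avoids the extra gauche interactions of either cis conformer, as in the familiar base-induced change of 5β- into 5α-configured 4- and 6-oxo steroids, and should therefore predominate at equilibrium while C10 is untouched.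

Step 7
Reactants: 13 trans-fused enedione
Product: 14 trans-fused 4,4-(ethylenedioxy)-10-methyl-octal-8-en-7-one (C4 of 13 as its 1,3-dioxolane)
Conditions: Me3SiOCH2CH2OSiMe3 (1.5 equiv), Me3SiOTf (5 mol%), CH2Cl2, −78 → −20 °C; pyridine quench
Reagents that add atoms: 1,2-bis(trimethylsilyloxy)ethane, C[Si](C)(C)OCCO[Si](C)(C)C
Why: Silyl-triflate-catalysed ketalisation with the bis-silyl ether of ethylene glycol is selective for the saturated C4 ketone over the conjugated C7 ketone and runs cold enough not to enolise C5, so the trans fusion is carried over and no stereocentre is formed.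

Step 8
Reactants: 14 enone ketal
Product: 15 8-(hydroxymethyl) enone ketal (14 with CH2OH, C17, on C8)
Conditions: 37% aq. HCHO, DMAP (0.5 equiv), THF–H2O, 23 °C
Reagents that add atoms: formaldehyde, C=O
Why: Morita–Baylis–Hillman reaction, in which DMAP adds reversibly to C9, the resulting C8 enolate is hydroxymethylated by formaldehyde and loss of DMAP restores the enone; no stereocentre is formed and the ketal is inert to the weakly basic medium.

Step 9
Reactants: 15 8-(hydroxymethyl) enone ketal
Product: 16 tert-butyldimethylsilyl ether of 15 (C17–OTBS)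
Conditions: TBSCl, imidazole, CH2Cl2, 0 → 23 °C
Reagents that add atoms: tert-butyldimethylsilyl chloride, CC(C)(C)[Si](C)(C)Cl
Why: Routine silylation of the primary allylic alcohol, so that only the C7 oxygen can later enter the sigmatropic step.

Step 10
Reactants: 16 silyl ether
Product: 17 (7R)-allylic alcohol (16 with C7 as carbinol; O-7 syn to C20)
Conditions: NaBH4, CeCl3·7H2O, MeOH, −78 → −40 °C
Reagents that add atoms: none
Why: Luche 1,2-reduction, in which the small cerium-activated hydride attacks the C7 carbonyl of the rigid trans-fused enone along the axial trajectory on the face anti to C20, so that the pseudo-equatorial alcohol with its oxygen syn to C20 should be the main product.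

Step 11
Reactants: 17 (7R)-allylic alcohol; 18 N,N-dimethylacetamide dimethyl acetal
Product: 20 C9 acetamide (C9 bears CH2C(O)NMe2 syn to C20; alkene C7=C8; C8 bears CH2OTBS; C4 dioxolane), via ketene N,O-acetal 19 (not isolated)
Conditions: xylene, 140 °C, sealed vessel
Reagents that add atoms: none
Why: Eschenmoser–Claisen rearrangement, in which the ketene N,O-acetal formed on O-7 undergoes a suprafacial [3,3] shift across C7–C8=C9, so the new C9–C11 bond appears on the face that held the C7 oxygen (syn to C20), as when equatorial 3-oxygenated 4-ene steroids give 5-substituted products syn to the angular methyl; the alkene moves to C7=C8.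

Step 12
Reactants: 20 C9 acetamide
Product: 21 C17 alcohol of 20 (C8 bears CH2OH)
Conditions: Bu4NF, THF, 0 → 23 °C
Reagents that add atoms: none
Why: Fluoride cleavage of the primary silyl ether, in which the tertiary amide, unlike an ester, cannot lactonise onto the liberated C17 hydroxyl.

Step 13
Reactants: 21 C17 alcohol
Product: 24 8(17)-methylene amide ketal (exocyclic C8=C17; C7 is CH2), via sulfonylhydrazine 22 (not isolated), via allylic diazene 23 (not isolated)
Conditions: 2-nitrobenzenesulfonylhydrazide, PPh3, diethyl azodicarboxylate, N-methylmorpholine, −30 °C, then 23 °C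
Reagents that add atoms: none
Why: Mitsunobu displacement of the C17 hydroxyl by the sulfonylhydrazide, loss of arenesulfinic acid on warming and retro-ene fragmentation of the allylic diazene deliver hydrogen to C7 and move the alkene to C8=C17 with loss of N2 (reductive allylic transposition), leaving C9 untouched.

Step 14
Reactants: 24 8(17)-methylene amide ketal
Product: 25 4-oxo amide (24 with C4 as ketone; H-5 anti to C20)
Conditions: 1 M HCl, THF, 23 °C
Reagents that add atoms: water, O
Why: Acid-catalysed ketal hydrolysis, helped by relief of the syn-axial contact between a ketal oxygen and C20, is tolerated by the amide and the 1,1-disubstituted alkene and leaves C5 in its more stable trans arrangement.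

Step 15
Reactants: 25 4-oxo amide
Product: 27 4-formyl amide (CHO on C4; mixture of C4 epimers), via enol ether 26 (not isolated)
Conditions: MeOCH2PPh3Cl, KOt-Bu, THF, 0 → 23 °C; then 1 M HCl, THF, 23 °C
Reagents that add atoms: (methoxymethyl)triphenylphosphonium chloride, COC[P+](c1ccccc1)(c1ccccc1)c1ccccc1.[Cl-]; water, O
Why: Wittig methoxymethylenation of the C4 ketone followed by enol ether hydrolysis gives the one-carbon-homologated aldehyde, and the mixed configuration at C4 is irrelevant because C4 next receives a second, identical arm.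

Step 16
Reactants: 27 4-formyl amide
Product: 29 18,19-diol amide (C4 bears two CH2OH), via hydroxy aldehyde 28 (not isolated)
Conditions: 37% aq. HCHO (excess), KOH, MeOH–H2O, 60 °C
Reagents that add atoms: formaldehyde, C=O
Why: Tollens reaction, in which aldol addition of the C4 enolate to formaldehyde creates the quaternary carbon and crossed Cannizzaro hydride transfer from a second formaldehyde reduces the now non-enolisable aldehyde, giving two identical hydroxymethyl groups so that C4 is not a stereocentre.

Step 17
Reactants: 29 18,19-diol amide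
Product: 30 18,19-dihydroxy C12 aldehyde (C9 bears CH2CHO)
Conditions: LiAlH(OEt)3 (4 equiv, made from LiAlH4 and EtOAc in Et2O at 0 °C), THF, 0 °C; then aq. potassium sodium tartrate
Reagents that add atoms: none
Why: Partial reduction of the N,N-dimethylamide by the alkoxyaluminium hydride stops at the tetrahedral aminal aluminate, which releases the aldehyde only on work-up, while the two hydroxyls are carried as alkoxyaluminates at the cost of extra reagent.

Step 18
Reactants: 30 18,19-dihydroxy C12 aldehyde; 31 2-(triphenylphosphoranylidene)propanal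
Product: 32 (12E)-enal diol (C9 bears CH2CH=C(CH3)CHO)
Conditions: toluene, 90 °C
Reagents that add atoms: none
Why: Wittig olefination with the formyl-stabilised ylide gives the (E)-2-methyl enal under the usual thermodynamic control of stabilised ylides, which sets the 12E alkene.

Step 19
Reactants: 32 (12E)-enal diol
Product: 33 ent-labda-8(17),12E,14-triene-18,19-diol
Conditions: Ph3PCH3Br, KOt-Bu (4 equiv each), THF, 0 → 23 °C
Reagents that add atoms: methyltriphenylphosphonium bromide, C[P+](c1ccccc1)(c1ccccc1)c1ccccc1.[Br-]
Why: Wittig methylenation of the enal completes the conjugated diene without affecting the 12E geometry, the excess ylide compensating for deprotonation of the diol.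

Step 20
Reactants: 33 triene diol
Product: 34 ent-labda-8(17),12E,14-triene-18,19-diyl diacetate (5S,9R,10S; CNP0129553.1)
Conditions: Ac2O, pyridine, DMAP (cat.), CH2Cl2, 23 °C
Reagents that add atoms: acetic anhydride, CC(=O)OC(C)=O
Why: DMAP-catalysed acetylation of both primary alcohols; no stereocentre or alkene is affected.

Compound list
1 | methacrolein (2-methylprop-2-enal) | CC(=C)C=O | starting material
2 | but-3-en-1-ylmagnesium bromide | C=CCC[Mg]Br | starting material
3 | trimethyl[(2-methylhepta-1,6-dien-1-yl)oxy]silane (not isolated) | C=CCCCC(C)=CO[Si](C)(C)C | intermediate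
4 | 2-methylhept-6-enal (racemic) | C=CCCCC(C)C=O | intermediate
5 | but-3-en-2-one | CC(=O)C=C | starting material
6 | 1-(2-methylhepta-1,6-dien-1-yl)pyrrolidine (not isolated) | C=CCCCC(C)=CN1CCCC1 | intermediate
7 | 2-methyl-2-(3-oxobutyl)hept-6-enal (not isolated) | C=CCCCC(C)(C=O)CCC(C)=O | intermediate
8 | 4-methyl-4-(pent-4-en-1-yl)cyclohex-2-en-1-one (racemic) | C=CCCCC1(C)C=CC(=O)CC1 | intermediate
9 | 4-methyl-4-(pent-4-en-1-yl)cyclohexa-2,5-dien-1-one | C=CCCCC1(C)C=CC(=O)C=C1 | intermediate
10 | 4-methyl-4-[3-(1,2,4-trioxolan-3-yl)propyl]cyclohexa-2,5-dien-1-one (not isolated) | O=C1C=CC(C)(CCCC2OCOO2)C=C1 | intermediate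
11 | 4-methyl-4-(4-oxobutyl)cyclohexa-2,5-dien-1-one | O=CCCCC1(C)C=CC(=O)C=C1 | intermediate
12 | (4aS,8aR)-4a-methyl-4a,5,6,7-tetrahydronaphthalene-2,8(1H,8aH)-dione; cis-fused, H-5 syn to C20 | C1=CC(=O)C[C@H]2C(=O)CCC[C@@]12C | intermediate
13 | (4aS,8aS)-4a-methyl-4a,5,6,7-tetrahydronaphthalene-2,8(1H,8aH)-dione; trans-fused, H-5 anti to C20 | C1=CC(=O)C[C@@H]2C(=O)CCC[C@@]12C | intermediate
14 | trans-fused 4,4-(ethylenedioxy)-10-methyl-octal-8-en-7-one | C1=CC(=O)C[C@@H]2C3(OCCO3)CCC[C@@]12C | intermediate
15 | 8-(hydroxymethyl) derivative of 14 | C1=C(CO)C(=O)C[C@@H]2C3(OCCO3)CCC[C@@]12C | intermediate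
16 | C17 tert-butyldimethylsilyl ether of 15 | C1=C(CO[Si](C)(C)C(C)(C)C)C(=O)C[C@@H]2C3(OCCO3)CCC[C@@]12C | intermediate
17 | (7R)-7-hydroxy compound from 16, O-7 syn to C20 | C1=C(CO[Si](C)(C)C(C)(C)C)[C@H](O)C[C@@H]2C3(OCCO3)CCC[C@@]12C | intermediate
18 | N,N-dimethylacetamide dimethyl acetal (1,1-dimethoxy-N,N-dimethylethanamine) | CN(C)C(C)(OC)OC | starting material
19 | O-7 ketene N,O-acetal of 17 (not isolated) | C1=C(CO[Si](C)(C)C(C)(C)C)[C@H](OC(=C)N(C)C)C[C@@H]2C3(OCCO3)CCC[C@@]12C | intermediate
20 | C9 N,N-dimethylacetamide, side chain syn to C20, C7=C8, C17–OTBS, C4 dioxolane | CN(C)C(=O)C[C@@H]1C(CO[Si](C)(C)C(C)(C)C)=CC[C@@H]2C3(OCCO3)CCC[C@@]12C | intermediate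
21 | C17 alcohol of 20 | CN(C)C(=O)C[C@@H]1C(CO)=CC[C@@H]2C3(OCCO3)CCC[C@@]12C | intermediate
22 | C17 N-(2-nitrophenylsulfonyl)hydrazine from 21 (not isolated) | CN(C)C(=O)C[C@@H]1C(CN(N)S(=O)(=O)c3ccccc3[N+](=O)[O-])=CC[C@@H]2C4(OCCO4)CCC[C@@]12C | intermediate
23 | C17 allylic diazene (not isolated) | CN(C)C(=O)C[C@@H]1C(CN=N)=CC[C@@H]2C3(OCCO3)CCC[C@@]12C | intermediate
24 | 8(17)-methylene amide ketal | CN(C)C(=O)C[C@@H]1C(=C)CC[C@@H]2C3(OCCO3)CCC[C@@]12C | intermediate
25 | 4-oxo-8(17)-methylene amide, H-5 anti to C20 | CN(C)C(=O)C[C@@H]1C(=C)CC[C@@H]2C(=O)CCC[C@@]12C | intermediate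
26 | C4 methoxymethylidene enol ether, E/Z mixture (not isolated) | CN(C)C(=O)C[C@@H]1C(=C)CC[C@@H]2C(=COC)CCC[C@@]12C | intermediate
27 | 4-formyl amide, mixture of C4 epimers | CN(C)C(=O)C[C@@H]1C(=C)CC[C@@H]2C(C=O)CCC[C@@]12C | intermediate
28 | 4-formyl-4-(hydroxymethyl) amide (not isolated) | CN(C)C(=O)C[C@@H]1C(=C)CC[C@@H]2C(CO)(C=O)CCC[C@@]12C | intermediate
29 | 4,4-bis(hydroxymethyl) amide (18,19-diol) | CN(C)C(=O)C[C@@H]1C(=C)CC[C@@H]2C(CO)(CO)CCC[C@@]12C | intermediate
30 | 18,19-dihydroxy C12 aldehyde | O=CC[C@@H]1C(=C)CC[C@@H]2C(CO)(CO)CCC[C@@]12C | intermediate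
31 | 2-(triphenylphosphoranylidene)propanal | CC(C=O)=P(c1ccccc1)(c1ccccc1)c1ccccc1 | starting material
32 | (12E)-enal diol | O=C/C(C)=C/C[C@@H]1C(=C)CC[C@@H]2C(CO)(CO)CCC[C@@]12C | intermediate
33 | ent-labda-8(17),12E,14-triene-18,19-diol | C=C/C(C)=C/C[C@@H]1C(=C)CC[C@@H]2C(CO)(CO)CCC[C@@]12C | intermediate
34 | ent-labda-8(17),12E,14-triene-18,19-diyl diacetate (5S,9R,10S) | C=C/C(C)=C/C[C@@H]1C(=C)CC[C@@H]2C(COC(C)=O)(COC(C)=O)CCC[C@@]12C | target

Total step count: 20. Longest linear sequence: 20 steps (the route is fully linear, 1 to 34).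

Steps most likely to fail

1. Step 5 (carbene-catalysed ring closure). The six-membered acyl transfer from an enolisable aliphatic aldehyde may be slow enough for aldol and benzoin-type self-condensation to consume the substrate, or the catalyst may discriminate the two arms poorly. Fallback: use a nitronate in place of the carbene-bound acyl anion. Setting out from 11, hydroxylamine hydrochloride and NaOAc (1 equiv, 0 °C, aldehyde before dienone carbonyl) give the aldoxime F1. NaBO3·4H2O in acetic acid at 55 °C oxidises it to the nitroalkane F2. A cinchona-alkaloid-derived tertiary-amine thiourea (10 mol%, toluene) catalyses the arm-selective 6-exo-trig intramolecular nitro-Michael addition to the cis-fused nitro enone F3. A Nef reaction (NaOMe, MeOH; then TiCl3, NH4OAc, H2O) unveils the C4 ketone and returns to the route at 12.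

2. Step 6 (correction of C5). The equilibrium may not lie far enough on the trans side in a bicycle whose cis form has two conformers, and prolonged base contact may open intramolecular aldol pathways. Fallback: keep the cis fusion through ring B, control C7 by the reagent, and equilibrate only when the equatorial C9 substituent disfavours the cis form. Setting out from 12, the conditions of steps 7–9 give the cis ketal F4, the cis hydroxymethyl enone F5 and the cis silyl ether F6. Corey–Bakshi–Shibata reduction ((S)-2-methyl-oxazaborolidine, BH3·SMe2, THF, −20 °C) gives the cis-fused (7R)-alcohol F7. Heating with 18 gives, through the cis ketene N,O-acetal F8, the cis amide F9. Bu4NF gives the cis allylic alcohol F10. The Mitsunobu–diazene sequence passes through the cis sulfonylhydrazine F11 and the cis allylic diazene F12 to the cis exocyclic alkene F13. Dilute HCl gives the cis keto amide F14, which NaOMe in MeOH at 23 °C equilibrates to 25, where the route is rejoined.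

3. Step 8 (hydroxymethylation of C8). Addition of the amine catalyst to C9, next to the quaternary C10, may be too slow, or the hindered zwitterion may not be trapped by formaldehyde. Fallback: halogenation and cross-coupling. Setting out from 14, iodine and pyridine in CH2Cl2 give the α-iodo enone F15. Stille coupling with (tributylstannyl)methanol (Pd(PPh3)4, 1,4-dioxane, 90 °C) then gives 15, where the route is rejoined.

Further compounds
F1 | step 5 | 4-(1-methyl-4-oxocyclohexa-2,5-dien-1-yl)butanal oxime | ON=CCCCC1(C)C=CC(=O)C=C1
F2 | step 5 | 4-methyl-4-(4-nitrobutyl)cyclohexa-2,5-dien-1-one | O=C1C=CC(C)(CCCC[N+](=O)[O-])C=C1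
F3 | step 5 | cis-fused 10-methyl-4-nitro-octal-8-en-7-one (C4 epimers) | C1=CC(=O)C[C@H]2C([N+](=O)[O-])CCC[C@@]12C
F4 | step 6 | cis-fused C4 dioxolane of 12 (C5 epimer of 14) | C1=CC(=O)C[C@H]2C3(OCCO3)CCC[C@@]12C
F5 | step 6 | cis-fused 8-(hydroxymethyl) enone ketal (C5 epimer of 15) | C1=C(CO)C(=O)C[C@H]2C3(OCCO3)CCC[C@@]12C
F6 | step 6 | cis-fused C17 silyl ether (C5 epimer of 16) | C1=C(CO[Si](C)(C)C(C)(C)C)C(=O)C[C@H]2C3(OCCO3)CCC[C@@]12C
F7 | step 6 | cis-fused (7R)-allylic alcohol (C5 epimer of 17) | C1=C(CO[Si](C)(C)C(C)(C)C)[C@H](O)C[C@H]2C3(OCCO3)CCC[C@@]12C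
F8 | step 6 | cis-fused ketene N,O-acetal (C5 epimer of 19) | C1=C(CO[Si](C)(C)C(C)(C)C)[C@H](OC(=C)N(C)C)C[C@H]2C3(OCCO3)CCC[C@@]12C
F9 | step 6 | cis-fused C9 acetamide (C5 epimer of 20) | CN(C)C(=O)C[C@@H]1C(CO[Si](C)(C)C(C)(C)C)=CC[C@H]2C3(OCCO3)CCC[C@@]12C
F10 | step 6 | cis-fused C17 alcohol (C5 epimer of 21) | CN(C)C(=O)C[C@@H]1C(CO)=CC[C@H]2C3(OCCO3)CCC[C@@]12C
F11 | step 6 | cis-fused C17 sulfonylhydrazine (C5 epimer of 22) | CN(C)C(=O)C[C@@H]1C(CN(N)S(=O)(=O)c3ccccc3[N+](=O)[O-])=CC[C@H]2C4(OCCO4)CCC[C@@]12C
F12 | step 6 | cis-fused allylic diazene (C5 epimer of 23) | CN(C)C(=O)C[C@@H]1C(CN=N)=CC[C@H]2C3(OCCO3)CCC[C@@]12C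
F13 | step 6 | cis-fused 8(17)-methylene amide ketal (C5 epimer of 24) | CN(C)C(=O)C[C@@H]1C(=C)CC[C@H]2C3(OCCO3)CCC[C@@]12C
F14 | step 6 | cis-fused 4-oxo amide (C5 epimer of 25) | CN(C)C(=O)C[C@@H]1C(=C)CC[C@H]2C(=O)CCC[C@@]12C
F15 | step 8 | 8-iodo derivative of 14 | C1=C(I)C(=O)C[C@@H]2C3(OCCO3)CCC[C@@]12C
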